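**Retrosynthetic overview**
1. Target 12 ⇐ dearomative gem‑diprenylation at C5 of the dihydrobenzofuran diol 10 (last step; converts the arene into the cyclohexadienone core).
2. 10 ⇐ debenzylation of 9; 9 ⇐ prenylphenol 7 by a phenol‑directed asymmetric epoxidation / 5‑exo epoxide opening (new step; forms the dihydrofuran ring and sets the only stereocentre, 2R).
3. 7 ⇐ 4‑O‑benzylation of mono‑prenyl acylphloroglucinol 5, so that only the oxygen ortho to the acyl group can close the furan.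
4. 5 ⇐ C‑prenylation of 3; 3 ⇐ Friedel–Crafts acylation of phloroglucinol 1 with isobutyryl chloride 2.
5. Ring order: benzene ring purchased → dihydrofuran ring (step 4) → dearomatised carbocycle (step 6).

Assumption: the target is treated as the enol tautomer drawn in the given SMILES (the stereocentre is R), and the (R,R)‑ligand of step 4 is taken to give the (S)‑epoxide; if the facial sense is the opposite, the (S,S)‑ligand is used.

**Step 1**
Reactants: 1 phloroglucinol (benzene‑1,3,5‑triol); 2 isobutyryl chloride (2‑methylpropanoyl chloride)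
Product: 3 2‑methyl‑1‑(2,4,6‑trihydroxyphenyl)propan‑1‑one
Conditions: AlCl3 (3.5 equiv), PhNO2/CH2Cl2, 0 → 60 °C; then 1 M HCl
Reagents that add atoms: isobutyryl chloride (2), CC(C)C(Cl)=O
Why: Friedel–Crafts C‑acylation of the very electron‑rich phloroglucinol ring stops at mono‑acylation because the chelated aryl ketone deactivates the product.

**Step 2**
Reactants: 3 2‑methyl‑1‑(2,4,6‑trihydroxyphenyl)propan‑1‑one; 4 prenyl bromide (1‑bromo‑3‑methylbut‑2‑ene)
Product: 5 2‑methyl‑1‑[2,4,6‑trihydroxy‑3‑(3‑methylbut‑2‑en‑1‑yl)phenyl]propan‑1‑one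
Conditions: prenyl bromide (0.9 equiv), 10% aq KOH, 0 °C; then acidify, chromatography (unreacted 3 recovered)
Reagents that add atoms: prenyl bromide (4), CC(C)=CCBr
Why: C‑alkylation of the ambident phloroglucinolate in water (hydrogen bonding shields the oxygens and directs attack through carbon), kept at mono‑prenylation by limiting the bromide.

**Step 3**
Reactants: 5 2‑methyl‑1‑[2,4,6‑trihydroxy‑3‑(3‑methylbut‑2‑en‑1‑yl)phenyl]propan‑1‑one; 6 benzyl bromide
Product: 7 1‑[4‑(benzyloxy)‑2,6‑dihydroxy‑3‑(3‑methylbut‑2‑en‑1‑yl)phenyl]‑2‑methylpropan‑1‑one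
Conditions: BnBr (1.05 equiv), K2CO3 (1.1 equiv), acetone, rt
Reagents that add atoms: benzyl bromide (6), BrCc1ccccc1
Why: Williamson etherification is selective for the 4‑OH, which is para to the ketone, the most acidic and not hydrogen‑bonded to the carbonyl; this blocks the one oxygen that could close the wrong (5‑acyl, linear) furan.

**Step 4**
Reactants: 7 1‑[4‑(benzyloxy)‑2,6‑dihydroxy‑3‑(3‑methylbut‑2‑en‑1‑yl)phenyl]‑2‑methylpropan‑1‑one
Product: 9 1‑[(2R)‑4‑(benzyloxy)‑6‑hydroxy‑2‑(2‑hydroxypropan‑2‑yl)‑2,3‑dihydro‑1‑benzofuran‑7‑yl]‑2‑methylpropan‑1‑one, via (S)‑epoxide 8 (not isolated)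
Conditions: Hf(OtBu)4 (10 mol %), (R,R)‑cyclohexane‑1,2‑diamine‑derived C2‑symmetric bis‑hydroxamic acid ligand (N,N'‑dihydroxy‑N,N'‑bis(diarylacetyl); 12 mol %), cumene hydroperoxide (1.5 equiv), DMPU (1 equiv), 4 Å MS, toluene, 0 °C → rt; then K2CO3 (0.2 equiv), MeOH, rt, one pot
Reagents that add atoms: cumene hydroperoxide, CC(C)(OO)c1ccccc1
Why: Proposed new method: the 2‑OH of 7 is a rigid bishomoallylic hydroxyl (O–C(aryl)=C(aryl)–CH2–CH=CMe2), so its phenoxide can bind a chiral Hf(IV) bis‑hydroxamate next to an η2‑cumylperoxide and receive the peroxide oxygen intramolecularly on one enantioface of the prenyl alkene (the benzylated O4 and the remote 6‑OH cannot reach it), giving (S)‑epoxide 8, which the same phenol opens 5‑exo‑tet with inversion at the CH carbon (base finish) to close the dihydrofuran and set 2R; the closest known reaction type is the Hf/Zr bis‑hydroxamic acid catalysed enantioselective hydroxyl‑directed epoxidation of homoallylic and bishomoallylic alkanols, which has not been shown with a phenol as directing group or coupled to this cycloetherification.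

**Step 5**
Reactants: 9 1‑[(2R)‑4‑(benzyloxy)‑6‑hydroxy‑2‑(2‑hydroxypropan‑2‑yl)‑2,3‑dihydro‑1‑benzofuran‑7‑yl]‑2‑methylpropan‑1‑one
Product: 10 1‑[(2R)‑4,6‑dihydroxy‑2‑(2‑hydroxypropan‑2‑yl)‑2,3‑dihydro‑1‑benzofuran‑7‑yl]‑2‑methylpropan‑1‑one
Conditions: H2 (1 atm), 10% Pd/C, EtOAc, rt
Reagents that add atoms: none
Why: Hydrogenolysis of the aryl benzyl ether is clean because no alkene is present at this stage, and the chelated aryl ketone, the tertiary alcohol and the non‑benzylic C2–O stereocentre are inert.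

**Step 6**
Reactants: 10 1‑[(2R)‑4,6‑dihydroxy‑2‑(2‑hydroxypropan‑2‑yl)‑2,3‑dihydro‑1‑benzofuran‑7‑yl]‑2‑methylpropan‑1‑one; 4 prenyl bromide (1‑bromo‑3‑methylbut‑2‑ene)
Product: 12 garcinielliptone HC, via 5‑monoprenyl phenol 11 (not isolated)
Conditions: prenyl bromide (2.6 equiv), NaOMe (2.5 equiv), MeOH, 0 °C → rt; then 0.5 M HCl
Reagents that add atoms: prenyl bromide (4), CC(C)=CCBr
Why: Lupulone‑type alkylative dearomatisation: C5, flanked by both phenoxide oxygens, is the most nucleophilic carbon and is C‑prenylated twice in protic solvent, the second alkylation giving the gem‑diprenyl β‑triketone/vinylogous ester held by the enol hydrogen bond, with the C2 stereocentre untouched.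

**Compound list**
1 | phloroglucinol (benzene‑1,3,5‑triol) | Oc1cc(O)cc(O)c1 | starting material
2 | isobutyryl chloride | CC(C)C(Cl)=O | starting material
3 | 2‑methyl‑1‑(2,4,6‑trihydroxyphenyl)propan‑1‑one | CC(C)C(=O)c1c(O)cc(O)cc1O | intermediate
4 | prenyl bromide (1‑bromo‑3‑methylbut‑2‑ene) | CC(C)=CCBr | starting material
5 | 2‑methyl‑1‑[2,4,6‑trihydroxy‑3‑(3‑methylbut‑2‑en‑1‑yl)phenyl]propan‑1‑one | CC(C)C(=O)c1c(O)cc(O)c(CC=C(C)C)c1O | intermediate
6 | benzyl bromide | BrCc1ccccc1 | starting material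
7 | 1‑[4‑(benzyloxy)‑2,6‑dihydroxy‑3‑(3‑methylbut‑2‑en‑1‑yl)phenyl]‑2‑methylpropan‑1‑one | CC(C)C(=O)c1c(O)cc(OCc2ccccc2)c(CC=C(C)C)c1O | intermediate
8 | 1‑[4‑(benzyloxy)‑3‑{[(2S)‑3,3‑dimethyloxiran‑2‑yl]methyl}‑2,6‑dihydroxyphenyl]‑2‑methylpropan‑1‑one | CC(C)C(=O)c1c(O)cc(OCc2ccccc2)c(C[C@@H]3OC3(C)C)c1O | intermediate (not isolated)
9 | 1‑[(2R)‑4‑(benzyloxy)‑6‑hydroxy‑2‑(2‑hydroxypropan‑2‑yl)‑2,3‑dihydro‑1‑benzofuran‑7‑yl]‑2‑methylpropan‑1‑one | CC(C)C(=O)c1c(O)cc(OCc2ccccc2)c3c1O[C@@H](C(C)(C)O)C3 | intermediate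
10 | 1‑[(2R)‑4,6‑dihydroxy‑2‑(2‑hydroxypropan‑2‑yl)‑2,3‑dihydro‑1‑benzofuran‑7‑yl]‑2‑methylpropan‑1‑one | CC(C)C(=O)c1c(O)cc(O)c2c1O[C@@H](C(C)(C)O)C2 | intermediate
11 | 1‑[(2R)‑4,6‑dihydroxy‑2‑(2‑hydroxypropan‑2‑yl)‑5‑(3‑methylbut‑2‑en‑1‑yl)‑2,3‑dihydro‑1‑benzofuran‑7‑yl]‑2‑methylpropan‑1‑one | CC(C)C(=O)c1c(O)c(CC=C(C)C)c(O)c2c1O[C@@H](C(C)(C)O)C2 | intermediate (not isolated)
12 | garcinielliptone HC, (2R,7Z)‑7‑(1‑hydroxy‑2‑methylpropylidene)‑2‑(2‑hydroxypropan‑2‑yl)‑5,5‑bis(3‑methylbut‑2‑en‑1‑yl)‑2,3‑dihydro‑1‑benzofuran‑4,6(5H,7H)‑dione | CC(C)=CCC1(CC=C(C)C)C(=O)C2=C(O[C@@H](C(C)(C)O)C2)/C(=C(/O)C(C)C)C1=O | target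

**Total step count:** 6
**Longest linear sequence:** 6 steps (1 → 3 → 5 → 7 → 9 → 10 → 12)

**Three steps most likely to fail**

Step 4 (proposed new step). Risks are oxidation of the electron‑rich ring by the metal peroxide, catalyst sequestration by the o‑hydroxyaryl ketone chelate, low ee, and 6‑endo opening to the chromanol. The ee is checked on 9 by chiral HPLC. The fallback uses known chemistry, sets out from 7 and comes back at 9. Both free phenols of 7 are silylated (TBSOTf, 2,6‑lutidine, CH2Cl2, 0 °C) to give 1‑[4‑(benzyloxy)‑2,6‑bis{[tert‑butyl(dimethyl)silyl]oxy}‑3‑(3‑methylbut‑2‑en‑1‑yl)phenyl]‑2‑methylpropan‑1‑one F3. Shi epoxidation of the prenyl group with the enantiomeric (L‑fructose‑type, made from L‑sorbose) Shi ketone (30 mol %), Oxone, K2CO3, Bu4NHSO4 in MeCN/dimethoxymethane/aqueous buffer at 0 °C gives 1‑[4‑(benzyloxy)‑2,6‑bis{[tert‑butyl(dimethyl)silyl]oxy}‑3‑{[(2S)‑3,3‑dimethyloxiran‑2‑yl]methyl}phenyl]‑2‑methylpropan‑1‑one F4. TBAF in THF (0 °C → rt) removes both silyl groups, and the liberated 2‑phenoxide opens the epoxide 5‑exo with inversion to give 9.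

Step 2. Risks are over‑prenylation to the 3,5‑diprenyl and gem‑diprenyl products and a modest yield. The fallback sets out from 3 and comes back at 7, so it replaces steps 2 and 3. Selective benzylation of the 4‑OH of 3 (BnBr, K2CO3, acetone) gives 1‑[4‑(benzyloxy)‑2,6‑dihydroxyphenyl]‑2‑methylpropan‑1‑one F1. Mono‑O‑prenylation of one of its two equivalent ortho hydroxyls (prenyl bromide 4, K2CO3, acetone, reflux; the second OH stays chelated) gives 1‑{4‑(benzyloxy)‑2‑hydroxy‑6‑[(3‑methylbut‑2‑en‑1‑yl)oxy]phenyl}‑2‑methylpropan‑1‑one F2. A thermal para‑Claisen–Cope rearrangement (N,N‑diethylaniline, about 195 °C) moves the prenyl group, with its normal connectivity, to the ring carbon para to the former ether oxygen, between OBn and the other ortho OH, which is 7.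

Step 6. Risks are O‑prenylation, competing alkylation at the ring‑fusion carbon C3a, and a sluggish second (quaternising) alkylation. The fallback sets out from 10 and comes back at 12. Pd‑catalysed Tsuji–Trost double allylation (Pd(PPh3)4 5 mol %, allyl methyl carbonate 2.5 equiv, THF, rt → 50 °C) is thermodynamically C‑selective because O‑allyl ethers re‑ionise, and gives (2R,7Z)‑7‑(1‑hydroxy‑2‑methylpropylidene)‑2‑(2‑hydroxypropan‑2‑yl)‑5,5‑di(prop‑2‑en‑1‑yl)‑2,3‑dihydro‑1‑benzofuran‑4,6(5H,7H)‑dione F5. Double olefin cross‑metathesis with excess 2‑methylbut‑2‑ene (Grubbs second‑generation catalyst, CH2Cl2, 40 °C) converts both allyl groups into prenyl groups and gives 12.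

**Further compounds**
F1 | step 2 | 1‑[4‑(benzyloxy)‑2,6‑dihydroxyphenyl]‑2‑methylpropan‑1‑one | CC(C)C(=O)c1c(O)cc(OCc2ccccc2)cc1O
F2 | step 2 | 1‑{4‑(benzyloxy)‑2‑hydroxy‑6‑[(3‑methylbut‑2‑en‑1‑yl)oxy]phenyl}‑2‑methylpropan‑1‑one | CC(C)C(=O)c1c(O)cc(OCc2ccccc2)cc1OCC=C(C)C
F3 | step 4 | 1‑[4‑(benzyloxy)‑2,6‑bis{[tert‑butyl(dimethyl)silyl]oxy}‑3‑(3‑methylbut‑2‑en‑1‑yl)phenyl]‑2‑methylpropan‑1‑one | CC(C)C(=O)c1c(O[Si](C)(C)C(C)(C)C)cc(OCc2ccccc2)c(CC=C(C)C)c1O[Si](C)(C)C(C)(C)C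
F4 | step 4 | 1‑[4‑(benzyloxy)‑2,6‑bis{[tert‑butyl(dimethyl)silyl]oxy}‑3‑{[(2S)‑3,3‑dimethyloxiran‑2‑yl]methyl}phenyl]‑2‑methylpropan‑1‑one | CC(C)C(=O)c1c(O[Si](C)(C)C(C)(C)C)cc(OCc2ccccc2)c(C[C@@H]3OC3(C)C)c1O[Si](C)(C)C(C)(C)C
F5 | step 6 | (2R,7Z)‑7‑(1‑hydroxy‑2‑methylpropylidene)‑2‑(2‑hydroxypropan‑2‑yl)‑5,5‑di(prop‑2‑en‑1‑yl)‑2,3‑dihydro‑1‑benzofuran‑4,6(5H,7H)‑dione | C=CCC1(CC=C)C(=O)C2=C(O[C@@H](C(C)(C)O)C2)/C(=C(/O)C(C)C)C1=O
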